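**Retrosynthetic overview**
1. Target ⇒ its tetra-O-TBS ether ⇒ (Stille, prenyl–SnBu3) the 5′-bromo isoflavanone. Rings A and B are bought as arenes. Ring C is the only ring made and is closed last.
2. Ring C: C4–C4a by intramolecular Friedel–Crafts acylation of a (2R)-2-aryl-3-aryloxypropanoic acid in which the O1–C2 ether is already in place.
3. CO2H ⇐ oxidative cleavage of an (E)-propenyl group. 3′-OH ⇐ ortho-formylation/Dakin oxidation of the 2′-phenol.
4. Key bond C1′–C3: aromatic Claisen [3,3] shift of an (R,Z)-1-methylallyl aryl ether, with 1,3-chirality transfer from C–O to C–C. This step also frees the 2′-OH.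
5. Allyl ether ⇐ (S)-but-3-yn-2-ol + 4-bromo-3-methoxyphenol (Mitsunobu, inversion), CH2O, 3,5-bis(TBSO)phenol (Mitsunobu), Lindlar.

Assumption: the stereocentre in the SMILES reads as (3R); (S)-but-3-yn-2-ol (≥98% ee), 4-bromo-3-methoxyphenol and tributyl(3-methylbut-2-enyl)stannane are catalogue items. TBS = tert-butyldimethylsilyl.

Step 1
Reactants: 1 phloroglucinol
Product: 2 3,5-bis(tert-butyldimethylsilyloxy)phenol
Conditions: TBSCl (2.0 equiv), imidazole, DMF, 0 °C → rt
Reagents that add atoms: tert-butyldimethylsilyl chloride, CC(C)(C)[Si](C)(C)Cl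
Why: O-silylation of a C3-symmetric triphenol can differ only in degree, so the bis-ether is separated from recyclable mono- and tris-ethers, and aryl TBS ethers survive the later steps yet leave with buffered fluoride.

Step 2
Reactants: 3 4-bromo-3-methoxyphenol; 4 (S)-but-3-yn-2-ol
Product: 5 1-bromo-4-[(2R)-but-3-yn-2-yloxy]-2-methoxybenzene
Conditions: PPh3, DIAD, THF, 0 °C → rt
Reagents that add atoms: none
Why: Mitsunobu etherification, in which the phenoxide attacks the propargylic oxyphosphonium salt by clean SN2, so the purchased (S) carbinol centre is inverted to (R) and, being propargylic rather than allylic, cannot leak through SN2′.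

Step 3
Reactants: 5 1-bromo-4-[(2R)-but-3-yn-2-yloxy]-2-methoxybenzene
Product: 7 (4R)-4-(4-bromo-3-methoxyphenoxy)pent-2-yn-1-ol, via alkynylmagnesium bromide 6 (not isolated)
Conditions: EtMgBr, THF, 0 °C → rt; (CH2O)n, 45 °C; then 1 M HCl
Reagents that add atoms: formaldehyde (from paraformaldehyde), C=O; ethylmagnesium bromide, CC[Mg]Br (its MgBr stays only in 6)
Why: Iotsich acetylide formation and 1,2-addition to formaldehyde, in which EtMgBr removes only the alkyne C–H (no halogen–metal exchange on the aryl bromide, unlike BuLi) and the ether stereocentre is a spectator.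

Step 4
Reactants: 7 (4R)-4-(4-bromo-3-methoxyphenoxy)pent-2-yn-1-ol; 2 3,5-bis(tert-butyldimethylsilyloxy)phenol
Product: 8 1-[(4R)-4-(4-bromo-3-methoxyphenoxy)pent-2-yn-1-yloxy]-3,5-bis(tert-butyldimethylsilyloxy)benzene
Conditions: PPh3, DIAD, toluene, 0 °C → rt
Reagents that add atoms: none
Why: A second Mitsunobu etherification, now at an unhindered primary propargylic alcohol, installs the future O1–C2 bond under neutral conditions that spare the aryl TBS ethers and the (R) centre.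

Step 5
Reactants: 8 the (R)-alkyne bis(aryl ether)
Product: 9 1-[(2Z,4R)-4-(4-bromo-3-methoxyphenoxy)pent-2-en-1-yloxy]-3,5-bis(tert-butyldimethylsilyloxy)benzene
Conditions: H2 (1 atm), Lindlar catalyst, quinoline, EtOAc, rt
Reagents that add atoms: none
Why: Lindlar semihydrogenation adds H2 syn and stops at the Z-alkene, the geometry that enforces a single Claisen transition state, while ArBr, the aryl ethers and the stereocentre are untouched.

Step 6
Reactants: 9 the (2Z,4R)-allyl aryl ether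
Product: 11 4-bromo-5-methoxy-2-[(2R,3E)-1-{3,5-bis(tert-butyldimethylsilyloxy)phenoxy}pent-3-en-2-yl]phenol, via ortho-dienone 10 (not isolated)
Conditions: PhNEt2, 180 °C, Ar, about 6 h
Reagents that add atoms: none
Why: In this aromatic Claisen rearrangement the suprafacial [3,3] shift makes C1′–C3 on the allyl face from which the C–O bond leaves and the Z-alkene tolerates only the transition state with the carbinol H inside (A1,3 strain), so (R,Z)-9 gives only the (E)-propenyl (R) product, the shift going to the ring-B carbon para to OMe (the other ortho site is walled in by the Br-buttressed OMe) and outrunning the ring-A ether, which lacks the accelerating α-methyl group and would have to join an OTBS-flanked ring carbon to a branched terminus.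

Step 7
Reactants: 11 the Claisen phenol
Product: 13 4-bromo-3-methoxy-6-[(2R,3E)-1-{3,5-bis(tert-butyldimethylsilyloxy)phenoxy}pent-3-en-2-yl]benzene-1,2-diol, via salicylaldehyde 12 (not isolated)
Conditions: MgCl2, Et3N, (CH2O)n, THF, reflux; then 0 °C, aq NaOH, 30% H2O2, 20 min; 1 M HCl
Reagents that add atoms: formaldehyde (from paraformaldehyde), C=O (its CHO stays only in 12); hydrogen peroxide, OO
Why: Magnesium-phenoxide-directed (Casnati–Skattebøl) ortho-formylation can strike only the one free ortho carbon C3′ and Dakin oxidation in the same pot swaps CHO for OH, with THF (not MeCN) avoiding Payne epoxidation of the alkene and the benzylic/allylic C–H far too weakly acidic to epimerise.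

Step 8
Reactants: 13 the catechol
Product: 14 1-bromo-4,5-bis(tert-butyldimethylsilyloxy)-2... written out: the 1,2-bis(TBS) ether of 13, i.e. (2R,3E)-2-[5-bromo-2,3-bis(TBSO)-4-methoxyphenyl]-1-[3,5-bis(TBSO)phenoxy]pent-3-ene
Conditions: TBSOTf (excess), 2,6-lutidine, CH2Cl2, 0 °C → rt
Reagents that add atoms: tert-butyldimethylsilyl triflate, CC(C)(C)[Si](C)(C)OS(=O)(=O)C(F)(F)F
Why: The silyl triflate caps both hindered catechol hydroxyls (O-silylation), its excess restores any ring-A silyl ether nicked by the base of step 7, and all four phenols now carry the same fluoride-labile group.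

Step 9
Reactants: 14 the tetra-TBS alkene
Product: 16 (2R)-2-[5-bromo-2,3-bis(TBSO)-4-methoxyphenyl]-3-[3,5-bis(TBSO)phenoxy]propanoic acid, via aldehyde 15 (not isolated)
Conditions: OsO4 (2 mol %), NaIO4, THF–H2O, 0 °C → rt; crude, NaClO2, NaH2PO4, 2-methyl-2-butene, t-BuOH–H2O, 0 °C → rt
Reagents that add atoms: osmium tetroxide, O=[Os](=O)(=O)=O, re-oxidised by sodium periodate, [Na+].[O-]I(=O)(=O)=O (carbonyl O); sodium chlorite, [Na+].[O-]Cl=O (second O of the acid)
Why: Lemieux–Johnson cleavage of the only alkene followed at once by Pinnick oxidation at pH about 4 keeps the α-aryl-β-aryloxy aldehyde away from any amine or storage, so neither enolisation nor E1cB loss of the aryloxide gets time, and the alkene scavenger keeps HOCl off ring A.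

Step 10
Reactants: 16 the (2R)-acid
Product: 18 (3R)-3-[5-bromo-2,3-bis(TBSO)-4-methoxyphenyl]-5,7-bis(TBSO)chroman-4-one, via mixed anhydride 17 (not isolated)
Conditions: (CF3CO)2O (1.5 equiv), CH2Cl2, 0 °C → rt
Reagents that add atoms: trifluoroacetic anhydride, O=C(OC(=O)C(F)(F)F)C(F)(F)F (its CF3CO stays only in 17)
Why: In this intramolecular Friedel–Crafts acylation the acyl trifluoroacetate is attacked by the trioxygenated ring A at either of its two equivalent ortho carbons (6-membered ring, one regioisomer), and the base-free, cold, weakly acidic medium gives no ketene or enolate path to racemisation.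

Step 11
Reactants: 18 the 5′-bromo isoflavanone
Product: 19 (3R)-3-[2,3-bis(TBSO)-4-methoxy-5-(3-methylbut-2-enyl)phenyl]-5,7-bis(TBSO)chroman-4-one
Conditions: Bu3SnCH2CH=CMe2 (1.5 equiv), Pd(PPh3)4 (5 mol %), toluene, 95 °C
Reagents that add atoms: tributyl(3-methylbut-2-en-1-yl)stannane, CCCC[Sn](CCCC)(CCCC)CC=C(C)C
Why: Migita–Kosugi–Stille coupling at the only C–Br bond, with C–C bond formation at the unsubstituted allyl terminus giving the linear prenyl group, runs without base or protic medium so the C3–H is not enolised, and it comes after the alkene cleavage so the prenyl alkene never meets an oxidant.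

Step 12
Reactants: 19 the tetra-TBS prenyl isoflavanone
Product: 20 (3R)-5,7-dihydroxy-3-[2,3-dihydroxy-4-methoxy-5-(3-methylbut-2-en-1-yl)phenyl]chroman-4-one
Conditions: TBAF (4.4 equiv), AcOH (5 equiv), THF, 0 °C, 30 min
Reagents that add atoms: none
Why: Fluoride desilylation of four aryl silyl ethers, with acetic acid protonating each phenoxide as it forms, so the medium stays slightly acidic, cold and brief, and this spares the prenyl alkene, the catechol and the base-labile (3R) centre.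

**Compound list**
1 | phloroglucinol | Oc1cc(O)cc(O)c1 | starting material
2 | 3,5-bis(tert-butyldimethylsilyloxy)phenol | Oc1cc(O[Si](C)(C)C(C)(C)C)cc(O[Si](C)(C)C(C)(C)C)c1 | intermediate
3 | 4-bromo-3-methoxyphenol | COc1cc(O)ccc1Br | starting material
4 | (S)-but-3-yn-2-ol | C[C@H](O)C#C | starting material
5 | 1-bromo-4-[(2R)-but-3-yn-2-yloxy]-2-methoxybenzene | C[C@@H](Oc1ccc(Br)c(OC)c1)C#C | intermediate
6 | bromomagnesium acetylide of 5 | C[C@@H](Oc1ccc(Br)c(OC)c1)C#C[Mg]Br | intermediate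
7 | (4R)-4-(4-bromo-3-methoxyphenoxy)pent-2-yn-1-ol | C[C@@H](Oc1ccc(Br)c(OC)c1)C#CCO | intermediate
8 | 1-[(4R)-4-(4-bromo-3-methoxyphenoxy)pent-2-yn-1-yloxy]-3,5-bis(TBSO)benzene | C[C@@H](Oc1ccc(Br)c(OC)c1)C#CCOc1cc(O[Si](C)(C)C(C)(C)C)cc(O[Si](C)(C)C(C)(C)C)c1 | intermediate
9 | 1-[(2Z,4R)-4-(4-bromo-3-methoxyphenoxy)pent-2-en-1-yloxy]-3,5-bis(TBSO)benzene | C[C@@H](Oc1ccc(Br)c(OC)c1)/C=C\COc1cc(O[Si](C)(C)C(C)(C)C)cc(O[Si](C)(C)C(C)(C)C)c1 | intermediate
10 | 4-bromo-3-methoxy-6-[(2R,3E)-1-{3,5-bis(TBSO)phenoxy}pent-3-en-2-yl]cyclohexa-2,4-dien-1-one (ring sp3 centre left open, it is lost on tautomerisation) | O=C1C=C(OC)C(Br)=CC1[C@@H](/C=C/C)COc1cc(O[Si](C)(C)C(C)(C)C)cc(O[Si](C)(C)C(C)(C)C)c1 | intermediate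
11 | 4-bromo-5-methoxy-2-[(2R,3E)-1-{3,5-bis(TBSO)phenoxy}pent-3-en-2-yl]phenol | Oc1cc(OC)c(Br)cc1[C@@H](/C=C/C)COc1cc(O[Si](C)(C)C(C)(C)C)cc(O[Si](C)(C)C(C)(C)C)c1 | intermediate
12 | 5-bromo-2-hydroxy-6-methoxy-3-[(2R,3E)-1-{3,5-bis(TBSO)phenoxy}pent-3-en-2-yl]benzaldehyde | O=Cc1c(O)c([C@@H](/C=C/C)COc2cc(O[Si](C)(C)C(C)(C)C)cc(O[Si](C)(C)C(C)(C)C)c2)cc(Br)c1OC | intermediate
13 | 4-bromo-3-methoxy-6-[(2R,3E)-1-{3,5-bis(TBSO)phenoxy}pent-3-en-2-yl]benzene-1,2-diol | Oc1c(O)c(OC)c(Br)cc1[C@@H](/C=C/C)COc1cc(O[Si](C)(C)C(C)(C)C)cc(O[Si](C)(C)C(C)(C)C)c1 | intermediate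
14 | (2R,3E)-2-[5-bromo-2,3-bis(TBSO)-4-methoxyphenyl]-1-[3,5-bis(TBSO)phenoxy]pent-3-ene | CC(C)(C)[Si](C)(C)Oc1c(O[Si](C)(C)C(C)(C)C)c(OC)c(Br)cc1[C@@H](/C=C/C)COc1cc(O[Si](C)(C)C(C)(C)C)cc(O[Si](C)(C)C(C)(C)C)c1 | intermediate
15 | (2R)-2-[5-bromo-2,3-bis(TBSO)-4-methoxyphenyl]-3-[3,5-bis(TBSO)phenoxy]propanal | CC(C)(C)[Si](C)(C)Oc1c(O[Si](C)(C)C(C)(C)C)c(OC)c(Br)cc1[C@@H](C=O)COc1cc(O[Si](C)(C)C(C)(C)C)cc(O[Si](C)(C)C(C)(C)C)c1 | intermediate
16 | (2R)-2-[5-bromo-2,3-bis(TBSO)-4-methoxyphenyl]-3-[3,5-bis(TBSO)phenoxy]propanoic acid | CC(C)(C)[Si](C)(C)Oc1c(O[Si](C)(C)C(C)(C)C)c(OC)c(Br)cc1[C@@H](C(=O)O)COc1cc(O[Si](C)(C)C(C)(C)C)cc(O[Si](C)(C)C(C)(C)C)c1 | intermediate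
17 | mixed anhydride of 16 and trifluoroacetic acid | CC(C)(C)[Si](C)(C)Oc1c(O[Si](C)(C)C(C)(C)C)c(OC)c(Br)cc1[C@@H](C(=O)OC(=O)C(F)(F)F)COc1cc(O[Si](C)(C)C(C)(C)C)cc(O[Si](C)(C)C(C)(C)C)c1 | intermediate
18 | (3R)-3-[5-bromo-2,3-bis(TBSO)-4-methoxyphenyl]-5,7-bis(TBSO)chroman-4-one | COc1c(Br)cc([C@@H]2COc3cc(O[Si](C)(C)C(C)(C)C)cc(O[Si](C)(C)C(C)(C)C)c3C2=O)c(O[Si](C)(C)C(C)(C)C)c1O[Si](C)(C)C(C)(C)C | intermediate
19 | (3R)-3-[2,3-bis(TBSO)-4-methoxy-5-(3-methylbut-2-enyl)phenyl]-5,7-bis(TBSO)chroman-4-one | COc1c(CC=C(C)C)cc([C@@H]2COc3cc(O[Si](C)(C)C(C)(C)C)cc(O[Si](C)(C)C(C)(C)C)c3C2=O)c(O[Si](C)(C)C(C)(C)C)c1O[Si](C)(C)C(C)(C)C | intermediate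
20 | (3R)-5,7-dihydroxy-3-[2,3-dihydroxy-4-methoxy-5-(3-methylbut-2-en-1-yl)phenyl]chroman-4-one | COc1c(CC=C(C)C)cc([C@@H]2COc3cc(O)cc(O)c3C2=O)c(O)c1O | target

**Step count and risks**
Total step count: 12. Longest linear sequence: 11 (steps 2–12, from 3 and 4). Step 1 is a one-step side branch.

**Step 6 (Claisen).** Compound 9 holds two allyl aryl ethers, so the ring-A ether could rearrange too. Long heating could also start an abnormal Claisen process.
- The fallback sets out from 7 and comes back at 14. It runs the rearrangement before ring A is attached.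
- Compound 7 is semihydrogenated (Lindlar) to (2Z,4R)-4-(4-bromo-3-methoxyphenoxy)pent-2-en-1-ol F1.
- Heating in PhNEt2 at 180 °C takes it through the ortho-dienone F2 to the phenol-alcohol F3. Here the only allyl aryl ether present is the correct one.
- The same formylation/Dakin pot, now with no silyl ether exposed to base, passes through the salicylaldehyde F4 to the catechol-alcohol F5.
- TBSOTf/2,6-lutidine gives the tris-silyl ether F6.
- PPTS in MeOH frees only the aliphatic oxygen to give the primary alcohol F7, because aryl TBS ethers are acid-stable.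
- Mitsunobu coupling of this alcohol with 2 gives 14. The detour costs one extra step.

**Step 7 (formylation/Dakin).** The carbon to be formylated sits between OH and a buttressed OMe. The alkaline peroxide can also strip ring-A silyl ethers.
- The fallback sets out from 11 and comes back at 13. It replaces the C1 detour by direct oxygen transfer.
- IBX in DMF at rt binds the phenol and delivers oxygen to the unsubstituted ortho carbon. The other ortho carbon carries the bulky side chain.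
- This gives the ortho-quinone F8, which aqueous Na2S2O4 reduces to 13 in the same flask, with no base present.

**Step 11 (Stille).** Hours at 95 °C next to an enolisable α-aryl ketone may erode the ee, and some reverse-prenyl isomer may form.
- The fallback sets out from 16 and comes back at 19. It moves the coupling in front of the ring closure, where the stereocentre sits beside a carboxylic acid that does not enolise.
- Compound 16, the stannane and Pd(PPh3)4 in toluene at 95 °C give the prenylated acid F9.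
- TFAA in CH2Cl2 at −10 → 0 °C with short contact closes ring C through the prenylated mixed anhydride F10 to 19. The cold, brief conditions are chosen so that trifluoroacetic acid does not add to the prenyl alkene.

**Further compounds**
F1 | step 6 | (2Z,4R)-4-(4-bromo-3-methoxyphenoxy)pent-2-en-1-ol | C[C@@H](Oc1ccc(Br)c(OC)c1)/C=C\CO
F2 | step 6 | 4-bromo-6-[(2R,3E)-1-hydroxypent-3-en-2-yl]-3-methoxycyclohexa-2,4-dien-1-one | O=C1C=C(OC)C(Br)=CC1[C@@H](/C=C/C)CO
F3 | step 6 | 4-bromo-2-[(2R,3E)-1-hydroxypent-3-en-2-yl]-5-methoxyphenol | Oc1cc(OC)c(Br)cc1[C@@H](/C=C/C)CO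
F4 | step 6 | 5-bromo-2-hydroxy-3-[(2R,3E)-1-hydroxypent-3-en-2-yl]-6-methoxybenzaldehyde | O=Cc1c(O)c([C@@H](/C=C/C)CO)cc(Br)c1OC
F5 | step 6 | 4-bromo-6-[(2R,3E)-1-hydroxypent-3-en-2-yl]-3-methoxybenzene-1,2-diol | Oc1c(O)c(OC)c(Br)cc1[C@@H](/C=C/C)CO
F6 | step 6 | tris-TBS ether of F5 | CC(C)(C)[Si](C)(C)Oc1c(O[Si](C)(C)C(C)(C)C)c(OC)c(Br)cc1[C@@H](/C=C/C)CO[Si](C)(C)C(C)(C)C
F7 | step 6 | (2R,3E)-2-[5-bromo-2,3-bis(TBSO)-4-methoxyphenyl]pent-3-en-1-ol | CC(C)(C)[Si](C)(C)Oc1c(O[Si](C)(C)C(C)(C)C)c(OC)c(Br)cc1[C@@H](/C=C/C)CO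
F8 | step 7 | 4-bromo-3-methoxy-6-[(2R,3E)-1-{3,5-bis(TBSO)phenoxy}pent-3-en-2-yl]cyclohexa-3,5-diene-1,2-dione | O=C1C(=O)C(OC)=C(Br)C=C1[C@@H](/C=C/C)COc1cc(O[Si](C)(C)C(C)(C)C)cc(O[Si](C)(C)C(C)(C)C)c1
F9 | step 11 | (2R)-2-[2,3-bis(TBSO)-4-methoxy-5-(3-methylbut-2-enyl)phenyl]-3-[3,5-bis(TBSO)phenoxy]propanoic acid | CC(C)(C)[Si](C)(C)Oc1c(O[Si](C)(C)C(C)(C)C)c(OC)c(CC=C(C)C)cc1[C@@H](C(=O)O)COc1cc(O[Si](C)(C)C(C)(C)C)cc(O[Si](C)(C)C(C)(C)C)c1
F10 | step 11 | mixed anhydride of F9 and trifluoroacetic acid | CC(C)(C)[Si](C)(C)Oc1c(O[Si](C)(C)C(C)(C)C)c(OC)c(CC=C(C)C)cc1[C@@H](C(=O)OC(=O)C(F)(F)F)COc1cc(O[Si](C)(C)C(C)(C)C)cc(O[Si](C)(C)C(C)(C)C)c1
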